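**Retrosynthetic overview**
- Target ⇐ diol methyl ester (global acetylation) ⇐ trans-fused Δ1-octalin acid: the C4 carboxyl delivers the C2–O bond by selenolactonisation, and methanolysis then selenoxide elimination moves the alkene to C1=C10.
- Rings A and B are disconnected together: C5–C10 and C3–C4 arise in one enantioselective intramolecular Diels–Alder reaction of an acyclic (E)-α-methyl-enal/(E)-diene, which also creates quaternary C4.
- Triene ⇐ 1,5-diene carrying the C8/C9 stereodiad, by B-alkyl Suzuki coupling (C5–C6) and Heck vinylation (C1–C2).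
- C8–C9 ⇐ Pd-catalysed branch-selective allyl–allyl coupling of an (E)-allyl chloride with (E)-crotylB(pin); the chloride comes from (R)-citronellol (source of C13) by ozonolysis, alkyne formation and carboalumination.
- Ring order: acyclic → A and B simultaneously → transient bridging γ-lactone, opened again.

Assumption: positions use halimane numbering; the antipodes of the chiral ligand (step 6) and catalyst (step 10) are those expected from published stereomodels and would be exchanged if the observed sense were opposite.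

**Step 1**
Reactants: 1 (R)-(+)-citronellol
Product: 2 (R)-citronellyl triisopropylsilyl ether
Conditions: TIPSCl, imidazole, CH2Cl2, 0 °C→rt
Reagents that add atoms: triisopropylsilyl chloride, CC(C)[Si](Cl)(C(C)C)C(C)C
Why: Imidazole-mediated O-silylation of the primary alcohol leaves the chiral-pool stereocentre (future C13, R) untouched and gives an ether that survives aqueous fluoride, organoaluminium and Lewis-acid steps.

**Step 2**
Reactants: 2 (R)-citronellyl triisopropylsilyl ether
Product: 4 (4R)-4-methyl-6-(triisopropylsilyloxy)hexanal, via secondary ozonide 3 (not isolated)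
Conditions: O3, CH2Cl2, −78 °C; Me2S, −78 °C→rt
Reagents that add atoms: ozone, [O-][O+]=O
Why: Ozonolysis with reductive work-up cleaves the trisubstituted alkene so that the former C6 of citronellol becomes the aldehyde carbon destined to be C9.

**Step 3**
Reactants: 4 (4R)-4-methyl-6-(triisopropylsilyloxy)hexanal
Product: 5 triisopropyl{[(3R)-3-methylhept-6-yn-1-yl]oxy}silane
Conditions: dimethyl (1-diazo-2-oxopropyl)phosphonate, K2CO3, MeOH, 0 °C→rt
Reagents that add atoms: Ohira–Bestmann reagent, COP(=O)(OC)C(=[N+]=[N-])C(C)=O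
Why: Ohira–Bestmann (Seyferth–Gilbert) homologation converts the aldehyde into the terminal alkyne under mild base that does not affect the silyl ether.

**Step 4**
Reactants: 5 triisopropyl{[(3R)-3-methylhept-6-yn-1-yl]oxy}silane
Product: 7 (2E,6R)-3,6-dimethyl-8-(triisopropylsilyloxy)oct-2-en-1-ol, via (E)-alkenyldimethylalane 6 (not isolated)
Conditions: Me3Al, Cp2ZrCl2 (cat.), CH2Cl2, rt; n-BuLi, −78 °C; (CH2O)n, THF, rt
Reagents that add atoms: trimethylaluminium, C[Al](C)C; paraformaldehyde (as formaldehyde), C=O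
Why: Negishi Zr-catalysed syn-carboalumination puts Me on the internal and Al on the terminal alkyne carbon, and the derived alanate adds to formaldehyde with retention, giving the (E)-trisubstituted allylic alcohol.

**Step 5**
Reactants: 7 (2E,6R)-3,6-dimethyl-8-(triisopropylsilyloxy)oct-2-en-1-ol
Product: 8 {[(3R,6E)-8-chloro-3,6-dimethyloct-6-en-1-yl]oxy}triisopropylsilane
Conditions: NCS, Me2S, CH2Cl2, −20→0 °C
Reagents that add atoms: N-chlorosuccinimide, O=C1CCC(=O)N1Cl
Why: Corey–Kim chlorination converts the primary allylic alcohol into the allylic chloride without allylic transposition or loss of E geometry.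

**Step 6**
Reactants: 8 {[(3R,6E)-8-chloro-3,6-dimethyloct-6-en-1-yl]oxy}triisopropylsilane; 9 (E)-crotylboronic acid pinacol ester
Product: 10 triisopropyl{[(3R,6R,7R)-3,6,7-trimethyl-6-vinylnon-8-en-1-yl]oxy}silane
Conditions: Pd2(dba)3 (2.5 mol%), (R)-MeO-furyl-BIPHEP (6 mol%), CsF, THF/H2O 10:1, 60 °C
Reagents that add atoms: none
Why: Morken-type branch-selective Pd-catalysed allyl–allyl cross-coupling joins the γ-carbons of both (E)-allyl units by 3,3′-reductive elimination through a chair-like bis(η1-allyl)Pd, so quaternary C9 and tertiary C8 form together, with the two methyls syn from the E,E geometries and the absolute sense from the ligand.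

**Step 7**
Reactants: 11 methacrolein
Product: 13 (E)-3-bromo-2-methylprop-2-enal, via 2,3-dibromo-2-methylpropanal 12 (not isolated)
Conditions: Br2, CH2Cl2, −78 °C; Et3N, 0 °C→rt
Reagents that add atoms: bromine, BrBr
Why: Bromine addition to the enal followed by E2 dehydrobromination gives the (E)-β-bromo-enal needed as the sp2 coupling partner.

**Step 8**
Reactants: 10 triisopropyl{[(3R,6R,7R)-3,6,7-trimethyl-6-vinylnon-8-en-1-yl]oxy}silane; 13 (E)-3-bromo-2-methylprop-2-enal
Product: 15 (2E,6R,7R,10R)-2,6,7,10-tetramethyl-12-(triisopropylsilyloxy)-7-vinyldodec-2-enal, via B-alkyl-9-BBN 14 (not isolated)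
Conditions: 9-BBN, THF, 0 °C→rt; then 13, PdCl2(dppf) (5 mol%), AsPh3, Cs2CO3, DMF/H2O, rt
Reagents that add atoms: none
Why: Anti-Markovnikov hydroboration with bulky 9-BBN selects the vinyl on tertiary C8 over the neopentyl-type vinyl on quaternary C9, and B-alkyl Suzuki–Miyaura coupling with retention installs the (E)-α-methyl enal (C4–C6).

**Step 9**
Reactants: 15 (2E,6R,7R,10R)-2,6,7,10-tetramethyl-12-(triisopropylsilyloxy)-7-vinyldodec-2-enal
Product: 16 (2E,6R,7S,10R)-7-[(1E)-buta-1,3-dien-1-yl]-2,6,7,10-tetramethyl-12-(triisopropylsilyloxy)dodec-2-enal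
Conditions: vinyl bromide (5 equiv), Pd(OAc)2 (10 mol%), P(o-tol)3, Et3N, MeCN, 80 °C, sealed tube
Reagents that add atoms: vinyl bromide, C=CBr
Why: Mizoroki–Heck vinylation adds at the unhindered terminus of the remaining vinyl group, β-hydride elimination is possible only away from the quaternary carbon so the (E)-1,3-diene results, and the trisubstituted enal is inert.

**Step 10**
Reactants: 16 (2E,6R,7S,10R)-7-[(1E)-buta-1,3-dien-1-yl]-2,6,7,10-tetramethyl-12-(triisopropylsilyloxy)dodec-2-enal
Product: 17 trans-fused 15-(triisopropylsilyloxy)halim-1-en-18-al (4-CHO cis to H-5; H-10 trans to H-5; 8-Me and 9-Me cis to each other and trans to H-5)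
Conditions: (R)-o-tolyl-CBS-oxazaborolidine (20 mol%), Tf2NH (18 mol%), CH2Cl2, −40→−20 °C
Reagents that add atoms: none
Why: Chiral oxazaborolidinium-catalysed intramolecular Diels–Alder reaction forms rings A and B at once: the tether fixes the regiochemistry, suprafacial addition to the (E)-enal puts 4-CHO cis to H-5, the catalyst-shielded enal face sets C4/C5 relative to C8/C9, and the CHO-endo chair-like transition state gives the trans fusion (C10 is planarised later).

**Step 11**
Reactants: 17 trans-fused 15-(triisopropylsilyloxy)halim-1-en-18-al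
Product: 18 trans-fused 15-(triisopropylsilyloxy)halim-1-en-18-oic acid
Conditions: NaClO2, NaH2PO4, 2-methyl-2-butene, t-BuOH/H2O, rt
Reagents that add atoms: sodium chlorite, [Na+].[O-]Cl=O
Why: Pinnick oxidation converts the neopentyl aldehyde into the acid without touching the ring alkene or the silyl ether.

**Step 12**
Reactants: 18 trans-fused 15-(triisopropylsilyloxy)halim-1-en-18-oic acid
Product: 19 1α-phenylseleno-18,2β-olide (γ-lactone bridging C4 and C2; PhSe on C1 anti to the lactone oxygen)
Conditions: PhSeCl, Et3N, CH2Cl2, −78→0 °C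
Reagents that add atoms: phenylselenenyl chloride, Cl[Se]c1ccccc1
Why: Phenylselenolactonisation (5-exo, anti addition, ring A in a boat) lets the C4 carboxylate reach C2 only from its own face, so the C2–O configuration is relayed from C4 and PhSe ends on C1 cis to H-10.

**Step 13**
Reactants: 19 1α-phenylseleno-18,2β-olide
Product: 21 methyl 2β-hydroxy-15-(triisopropylsilyloxy)halim-1(10)-en-18-oate, via hydroxy selenide methyl ester 20 (not isolated)
Conditions: NaOMe (cat.), MeOH, 0 °C→rt; then 30% H2O2, pyridine, THF, 0 °C→rt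
Reagents that add atoms: methanol, CO
Why: Methanolysis opens the strained lactone first (a lactone-bridged Δ1(10) ring cannot accommodate ring B), and selenoxide syn-elimination then proceeds away from the carbinol carbon using the cis H-10 to give the C1=C10 allylic alcohol (Sharpless–Reich allylic alcohol synthesis).

**Step 14**
Reactants: 21 methyl 2β-hydroxy-15-(triisopropylsilyloxy)halim-1(10)-en-18-oate
Product: 23 CNP0209333.1, via diol ester 22 (not isolated)
Conditions: TBAF, THF, rt; then Ac2O, pyridine, DMAP, rt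
Reagents that add atoms: acetic anhydride, CC(=O)OC(C)=O
Why: Fluoride desilylation followed by DMAP-catalysed acetylation of the secondary allylic and the primary alcohol gives the diacetate; the hydroxy ester cannot relactonise because the bridged ene-lactone is too strained.

**Compound list**
1 | (R)-(+)-citronellol | CC(C)=CCC[C@@H](C)CCO | starting material
2 | (R)-citronellyl triisopropylsilyl ether | CC(C)=CCC[C@@H](C)CCO[Si](C(C)C)(C(C)C)C(C)C | intermediate
3 | secondary ozonide of 2 (1,2,4-trioxolane) | CC1(C)OOC(CC[C@@H](C)CCO[Si](C(C)C)(C(C)C)C(C)C)O1 | intermediate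
4 | (4R)-4-methyl-6-(triisopropylsilyloxy)hexanal | O=CCC[C@@H](C)CCO[Si](C(C)C)(C(C)C)C(C)C | intermediate
5 | triisopropyl{[(3R)-3-methylhept-6-yn-1-yl]oxy}silane | C#CCC[C@@H](C)CCO[Si](C(C)C)(C(C)C)C(C)C | intermediate
6 | (E)-alkenyldimethylalane from 5 (Al cis to the new methyl) | C[Al](C)/C=C(C)/CC[C@@H](C)CCO[Si](C(C)C)(C(C)C)C(C)C | intermediate
7 | (2E,6R)-3,6-dimethyl-8-(triisopropylsilyloxy)oct-2-en-1-ol | OC/C=C(C)/CC[C@@H](C)CCO[Si](C(C)C)(C(C)C)C(C)C | intermediate
8 | {[(3R,6E)-8-chloro-3,6-dimethyloct-6-en-1-yl]oxy}triisopropylsilane | ClC/C=C(C)/CC[C@@H](C)CCO[Si](C(C)C)(C(C)C)C(C)C | intermediate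
9 | (E)-crotylboronic acid pinacol ester | C/C=C/CB1OC(C)(C)C(C)(C)O1 | starting material
10 | triisopropyl{[(3R,6R,7R)-3,6,7-trimethyl-6-vinylnon-8-en-1-yl]oxy}silane | C=C[C@@](C)(CC[C@@H](C)CCO[Si](C(C)C)(C(C)C)C(C)C)[C@H](C)C=C | intermediate
11 | methacrolein | CC(=C)C=O | starting material
12 | 2,3-dibromo-2-methylpropanal (racemic) | CC(Br)(CBr)C=O | intermediate
13 | (E)-3-bromo-2-methylprop-2-enal | O=C/C(C)=C/Br | intermediate
14 | B-alkyl-9-BBN from hydroboration of the C8 vinyl group of 10 | C=C[C@@](C)(CC[C@@H](C)CCO[Si](C(C)C)(C(C)C)C(C)C)[C@H](C)CCB1C2CCCC1CCC2 | intermediate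
15 | (2E,6R,7R,10R)-2,6,7,10-tetramethyl-12-(triisopropylsilyloxy)-7-vinyldodec-2-enal | O=C/C(C)=C/CC[C@@H](C)[C@](C)(CC[C@@H](C)CCO[Si](C(C)C)(C(C)C)C(C)C)C=C | intermediate
16 | (2E,6R,7S,10R)-7-[(1E)-buta-1,3-dien-1-yl]-2,6,7,10-tetramethyl-12-(triisopropylsilyloxy)dodec-2-enal | O=C/C(C)=C/CC[C@@H](C)[C@](C)(CC[C@@H](C)CCO[Si](C(C)C)(C(C)C)C(C)C)/C=C/C=C | intermediate
17 | trans-fused 15-(triisopropylsilyloxy)halim-1-en-18-al (4-CHO cis to H-5; H-10 trans to H-5; 8-Me/9-Me cis, trans to H-5; side chain cis to H-5) | O=C[C@@]1(C)CC=C[C@@H]2[C@@H]1CC[C@@H](C)[C@]2(C)CC[C@@H](C)CCO[Si](C(C)C)(C(C)C)C(C)C | intermediate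
18 | trans-fused 15-(triisopropylsilyloxy)halim-1-en-18-oic acid (stereochemistry as 17) | OC(=O)[C@@]1(C)CC=C[C@@H]2[C@@H]1CC[C@@H](C)[C@]2(C)CC[C@@H](C)CCO[Si](C(C)C)(C(C)C)C(C)C | intermediate
19 | 1α-phenylseleno-15-(triisopropylsilyloxy)halimane-18,2β-olide (lactone O on C2 cis to C4 carbonyl; PhSe on C1 trans to it and cis to H-10) | O=C1O[C@@H]2C[C@@]1(C)[C@H]1CC[C@@H](C)[C@](C)(CC[C@@H](C)CCO[Si](C(C)C)(C(C)C)C(C)C)[C@@H]1[C@H]2[Se]c1ccccc1 | intermediate
20 | methyl 2β-hydroxy-1α-phenylseleno-15-(triisopropylsilyloxy)halimane-18-oate (trans-diequatorial OH/SePh) | COC(=O)[C@@]1(C)C[C@@H](O)[C@H]([Se]c2ccccc2)[C@@H]2[C@@H]1CC[C@@H](C)[C@]2(C)CC[C@@H](C)CCO[Si](C(C)C)(C(C)C)C(C)C | intermediate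
21 | methyl 2β-hydroxy-15-(triisopropylsilyloxy)halim-1(10)-en-18-oate (2-OH cis to 4-CO2Me and H-5) | COC(=O)[C@@]1(C)C[C@@H](O)C=C2[C@@H]1CC[C@@H](C)[C@]2(C)CC[C@@H](C)CCO[Si](C(C)C)(C(C)C)C(C)C | intermediate
22 | methyl 2β,15-dihydroxyhalim-1(10)-en-18-oate | COC(=O)[C@@]1(C)C[C@@H](O)C=C2[C@@H]1CC[C@@H](C)[C@]2(C)CC[C@@H](C)CCO | intermediate
23 | CNP0209333.1, methyl 2β,15-diacetoxyhalim-1(10)-en-18-oate, (2R,4S,5S,8R,9S,13R) in halimane numbering | COC(=O)[C@@]1(C)C[C@@H](OC(C)=O)C=C2[C@@H]1CC[C@@H](C)[C@]2(C)CC[C@@H](C)CCOC(C)=O | target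

**Step count and risks**
Total steps: 14. Longest linear sequence: 13 (steps 1–6 and 8–14).

Most likely to fail, first: step 6. A coupling that creates adjacent quaternary and tertiary centres is at the limit of the allyl–allyl method, and linear or mixed isomers may dominate. Fallback: from allylic alcohol 7, acylation with propionyl chloride/pyridine gives allyl propionate F1. An enantioselective Ireland–Claisen rearrangement (Corey's chiral diazaborolidine bromide, i-Pr2NEt, CH2Cl2; Z(O)-boron enolate, chair transition state) gives 2,3-dimethyl-3-vinyl acid F2. BH3·THF gives alcohol F3, Dess–Martin oxidation gives aldehyde F4, and methylenation with Ph3P=CH2 rejoins the route at 10.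

Second: step 10. The catalyst must override a small substrate bias from the C8/C9 tether, and an α-methyl enal is a slow dienophile. Fallback: from triene 16, Pinnick oxidation gives trienoic acid F5. Mixed-anhydride coupling (PivCl, Et3N; lithiated (S)-4-benzyloxazolidin-2-one) gives trienimide F6, so facial control comes from a covalent auxiliary. Me2AlCl-promoted Evans-type intramolecular Diels–Alder reaction gives cycloadduct imide F7, and LiOH/H2O2 cleavage rejoins the route at 18.

Third: step 12. Lactonisation of the equatorial carboxyl onto C2 needs a boat ring A and may be slow or reversible. Fallback: from acid 18, TMSCHN2 gives methyl ester F8. Intermolecular hydroxyselenenylation (N-(phenylseleno)phthalimide, H2O, CSA, equilibrating conditions) gives the trans-diequatorial hydroxy selenide, separated from its regioisomer, which is compound 20; the route continues from 20 with the H2O2 elimination.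

**Further compounds**
F1 | step 6 | allyl propionate | CCC(=O)OC/C=C(C)/CC[C@@H](C)CCO[Si](C(C)C)(C(C)C)C(C)C
F2 | step 6 | 2,3-dimethyl-3-vinyl acid | OC(=O)[C@@H](C)[C@](C)(CC[C@@H](C)CCO[Si](C(C)C)(C(C)C)C(C)C)C=C
F3 | step 6 | alcohol | OC[C@@H](C)[C@](C)(CC[C@@H](C)CCO[Si](C(C)C)(C(C)C)C(C)C)C=C
F4 | step 6 | aldehyde | O=C[C@@H](C)[C@](C)(CC[C@@H](C)CCO[Si](C(C)C)(C(C)C)C(C)C)C=C
F5 | step 10 | trienoic acid | OC(=O)/C(C)=C/CC[C@@H](C)[C@](C)(CC[C@@H](C)CCO[Si](C(C)C)(C(C)C)C(C)C)/C=C/C=C
F6 | step 10 | trienimide | O=C1OC[C@H](Cc2ccccc2)N1C(=O)/C(C)=C/CC[C@@H](C)[C@](C)(CC[C@@H](C)CCO[Si](C(C)C)(C(C)C)C(C)C)/C=C/C=C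
F7 | step 10 | cycloadduct imide | O=C1OC[C@H](Cc2ccccc2)N1C(=O)[C@@]1(C)CC=C[C@@H]2[C@@H]1CC[C@@H](C)[C@]2(C)CC[C@@H](C)CCO[Si](C(C)C)(C(C)C)C(C)C
F8 | step 12 | methyl ester | COC(=O)[C@@]1(C)CC=C[C@@H]2[C@@H]1CC[C@@H](C)[C@]2(C)CC[C@@H](C)CCO[Si](C(C)C)(C(C)C)C(C)C
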